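**Strategy**

The oxolane is cut at the C4–C5 bond (oxolan-3-ol numbering: C5 bears the catechol ring, C4 the CH2OH group). Ring oxygen, C5, C4 and the exocyclic CH2OH carbon are the retron of a Lewis-acid [1,3] O-to-C shift of a seven-membered cyclic vinyl acetal. In one operation a 2-aryl-4,5-dihydro-1,3-dioxepine ionises to a tethered aryl oxocarbenium/enol silane pair and recloses to the five-membered 2-aryl-oxolane-3-carbaldehyde: the ring contracts by two atoms, C4–C5 forms, both new stereocentres are set cis under control of the preset tertiary carbinol centre, and both acetal epimers converge. The precursor is a 5-benzyl-5-silyloxy-4,5-dihydro-1,3-dioxepine built from a (Z)-butenediol acetal by asymmetric epoxidation and selenoxide elimination.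

Key step: step 8

Remark (assumption): the facial sense of the Shi epoxidation is assigned with the spiro transition-state model, as for 1-substituted cycloalkenes; if the olefin reacted with the opposite sense, the enantiomeric ketone would be used. Dioxepine locants in the text are O1, C2 (acetal carbon), O3, C4–C7.

**Route**

Step 1
Reactants: 1 but-2-yne-1,4-diol
Product: 2 (E)-2-(tributylstannyl)but-2-ene-1,4-diol
Conditions: Bu3SnH, PdCl2(PPh3)2 (2 mol%), THF, 0 °C to rt
Reagents that add atoms: tributyltin hydride, CCCC[SnH](CCCC)CCCC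
Why: Palladium-catalysed hydrostannation adds H and Sn syn across the symmetric alkyne, which places the two CH2OH groups cis, the geometry needed later for the seven-membered acetal.

Step 2
Reactants: 2 (E)-2-(tributylstannyl)but-2-ene-1,4-diol; 3 3,4-dimethoxybenzyl bromide
Product: 4 (Z)-2-[(3,4-dimethoxyphenyl)methyl]but-2-ene-1,4-diol
Conditions: Pd(PPh3)4 (5 mol%), CuI (10 mol%), DMF, 50 °C
Reagents that add atoms: none
Why: Stille coupling of the alkenylstannane with the benzylic bromide proceeds with retention of olefin geometry, and copper(I) iodide is added to suppress cine substitution at the α-substituted stannane.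

Step 3
Reactants: 4 (Z)-2-[(3,4-dimethoxyphenyl)methyl]but-2-ene-1,4-diol; 5 3,4-bis(benzyloxy)benzaldehyde
Product: 6 2-[3,4-bis(benzyloxy)phenyl]-5-[(3,4-dimethoxyphenyl)methyl]-4,7-dihydro-1,3-dioxepine (racemic at C2)
Conditions: PPTS (5 mol%), benzene, reflux, Dean–Stark
Reagents that add atoms: none
Why: Acid-catalysed acetalisation of a cis-but-2-ene-1,4-diol with an aldehyde closes the 4,7-dihydro-1,3-dioxepine under water removal; the mild acid limits cyclodehydration of the diol, and the racemic acetal carbon is of no consequence because step 8 erases it.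

Step 4
Reactants: 6 2-[3,4-bis(benzyloxy)phenyl]-5-[(3,4-dimethoxyphenyl)methyl]-4,7-dihydro-1,3-dioxepine
Product: 7 (1S,7R)-4-[3,4-bis(benzyloxy)phenyl]-1-[(3,4-dimethoxyphenyl)methyl]-3,5,8-trioxabicyclo[5.1.0]octane (both C4 epimers)
Conditions: D-fructose-derived Shi ketone (0.3 equiv), Oxone, K2CO3, Bu4NHSO4 (cat.), MeCN–dimethoxymethane/aq. borate–EDTA buffer (pH 10.5), 0 °C
Reagents that add atoms: potassium peroxymonosulfate (active component of Oxone), [K+].[O-]S(=O)(=O)OO
Why: Shi epoxidation through the spiro transition state should deliver oxygen to one face of the trisubstituted olefin, fixing the future carbinol carbon as (S) in 7 under reagent control; the remote racemic acetal carbon only doubles the number of isomers carried forward.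

Step 5
Reactants: 7 (1S,7R)-epoxide
Product: 8 (5S,6S)-2-[3,4-bis(benzyloxy)phenyl]-5-[(3,4-dimethoxyphenyl)methyl]-6-(phenylselanyl)-1,3-dioxepan-5-ol (both C2 epimers)
Conditions: (PhSe)2, NaBH4, EtOH, 0 °C to reflux
Reagents that add atoms: diphenyl diselenide, c1ccc(cc1)[Se][Se]c1ccccc1
Why: Benzeneselenolate opens the trisubstituted epoxide by SN2 attack at the less substituted C6 with inversion, leaving the tertiary C5–O bond and its configuration untouched (first half of an epoxide-to-allylic-alcohol transposition).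

Step 6
Reactants: 8 (5S,6S)-hydroxy selenide
Product: 9 trimethyl{[(5S,6S)-2-[3,4-bis(benzyloxy)phenyl]-5-[(3,4-dimethoxyphenyl)methyl]-6-(phenylselanyl)-1,3-dioxepan-5-yl]oxy}silane (both C2 epimers)
Conditions: 1-(trimethylsilyl)imidazole, CH2Cl2, rt to 40 °C
Reagents that add atoms: 1-(trimethylsilyl)imidazole, C[Si](C)(C)n1ccnc1
Why: The neutral, highly reactive silyl imidazole caps the hindered tertiary alcohol, which would otherwise trap the oxocarbenium ion in step 8, without the Lewis acidity of silyl triflates that would open the acetal.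

Step 7
Reactants: 9 silyl ether selenide
Product: 11 {[(5R)-2-[3,4-bis(benzyloxy)phenyl]-5-[(3,4-dimethoxyphenyl)methyl]-4,5-dihydro-1,3-dioxepin-5-yl]oxy}trimethylsilane (both C2 epimers), via selenoxide 10 (not isolated)
Conditions: mCPBA (1.05 equiv), CH2Cl2, −78 °C; then i-Pr2NH, −78 °C to 40 °C
Reagents that add atoms: none
Why: Oxidation to the selenoxide and syn-elimination can only proceed towards C7 because C5 is quaternary, which gives the endocyclic enol ether (vinyl acetal); the amine scavenges benzeneselenenic acid before it can add back to the enol ether.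

Step 8
Reactants: 11 5-silyloxy-4,5-dihydro-1,3-dioxepine
Product: 14 (3R,4R,5R)-5-[3,4-bis(benzyloxy)phenyl]-3-[(3,4-dimethoxyphenyl)methyl]-4-(hydroxymethyl)oxolan-3-ol, via aldehyde 12 (not isolated), via silyl ether alcohol 13 (not isolated)
Conditions: TMSOTf (0.2 equiv), CH2Cl2, −78 °C; Et3N; then NaBH4, MeOH, −78 °C to rt; K2CO3, rt
Reagents that add atoms: none
Why: TMSOTf silylates the vinylic acetal oxygen O1, the C2–O1 bond ionises to an (E)-aryl oxocarbenium ion that stays tethered through O3–C4–C5 to a (Z)-enol silane, C6 adds to C2 and loss of Me3Si+ releases the oxolane-3-carbaldehyde 12 and the catalyst. This is the Lewis acid-mediated [1,3] O-to-C ring contraction of 4,5-dihydro-1,3-dioxepines (a vinyl acetal rearrangement of the Petasis–Ferrier family), and the oxolane (O3, C4, C5, C6, C2) closes in a 5-(enolexo)-endo-trig mode on the oxocarbenium ion. The aryl-bearing centre is set cis to the formyl group by kinetic control at −78 °C, the characteristic low-temperature outcome of this rearrangement, which is why the aldehyde is reduced in the same flask before it can epimerise or reopen. The formyl-bearing centre is set by the resident tertiary centre: the silyloxy group takes the inside position next to the Z-enol (inside-alkoxy effect, least A1,3 strain) and the benzyl group points away, so CHO ends up trans to benzyl and cis to oxygen. Both acetal epimers of 11 give the same ion pair, so the step is stereoconvergent, and the needed chemoselectivity, acetal ionisation before Ferrier-type loss of the tertiary allylic silyl ether, is secured by the electron-rich aryl acetal and the poor leaving-group ability of OSiMe3. NaBH4 then reduces the aldehyde and K2CO3/MeOH removes the trimethylsilyl ether to give 14.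

Step 9
Reactants: 14 bis(benzyl ether) diol
Product: 15 (3R,4R,5R)-5-(3,4-dihydroxyphenyl)-3-[(3,4-dimethoxyphenyl)methyl]-4-(hydroxymethyl)oxolan-3-ol
Conditions: H2 (1 atm), 10% Pd/C, EtOAc–MeOH, rt, stopped at full debenzylation
Reagents that add atoms: none
Why: Catalytic hydrogenolysis cleaves the two aryl benzyl ethers much faster than the cyclic benzylic C5–O bond under neutral conditions at 1 atm, so the oxolane and all three stereocentres should remain intact.

**Compound list**

1 | but-2-yne-1,4-diol | OCC#CCO | starting material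
2 | (E)-2-(tributylstannyl)but-2-ene-1,4-diol | OC/C=C(/[Sn](CCCC)(CCCC)CCCC)CO | intermediate
3 | 3,4-dimethoxybenzyl bromide | COc1ccc(CBr)cc1OC | starting material
4 | (Z)-2-[(3,4-dimethoxyphenyl)methyl]but-2-ene-1,4-diol | OC/C=C(/Cc1ccc(OC)c(OC)c1)CO | intermediate
5 | 3,4-bis(benzyloxy)benzaldehyde | O=Cc1ccc(OCc2ccccc2)c(OCc2ccccc2)c1 | starting material
6 | 2-[3,4-bis(benzyloxy)phenyl]-5-[(3,4-dimethoxyphenyl)methyl]-4,7-dihydro-1,3-dioxepine, racemic | COc1ccc(CC2=CCOC(c3ccc(OCc4ccccc4)c(OCc4ccccc4)c3)OC2)cc1OC | intermediate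
7 | (1S,7R)-4-[3,4-bis(benzyloxy)phenyl]-1-[(3,4-dimethoxyphenyl)methyl]-3,5,8-trioxabicyclo[5.1.0]octane, both epimers at the acetal carbon | COc1ccc(C[C@]2(O3)COC(c4ccc(OCc5ccccc5)c(OCc5ccccc5)c4)OC[C@H]23)cc1OC | intermediate
8 | (5S,6S)-2-[3,4-bis(benzyloxy)phenyl]-5-[(3,4-dimethoxyphenyl)methyl]-6-(phenylselanyl)-1,3-dioxepan-5-ol, both C2 epimers | COc1ccc(C[C@]2(O)COC(c3ccc(OCc4ccccc4)c(OCc4ccccc4)c3)OC[C@@H]2[Se]c5ccccc5)cc1OC | intermediate
9 | trimethylsilyl ether of 8, (5S,6S), both C2 epimers | COc1ccc(C[C@]2(O[Si](C)(C)C)COC(c3ccc(OCc4ccccc4)c(OCc4ccccc4)c3)OC[C@@H]2[Se]c5ccccc5)cc1OC | intermediate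
10 | selenoxide of 9, (5S,6S), configuration at Se undefined | COc1ccc(C[C@]2(O[Si](C)(C)C)COC(c3ccc(OCc4ccccc4)c(OCc4ccccc4)c3)OC[C@@H]2[Se](=O)c5ccccc5)cc1OC | intermediate (not isolated)
11 | {[(5R)-2-[3,4-bis(benzyloxy)phenyl]-5-[(3,4-dimethoxyphenyl)methyl]-4,5-dihydro-1,3-dioxepin-5-yl]oxy}trimethylsilane, both C2 epimers (descriptor at C5 changes from S to R through CIP priorities only) | COc1ccc(C[C@]2(O[Si](C)(C)C)COC(c3ccc(OCc4ccccc4)c(OCc4ccccc4)c3)OC=C2)cc1OC | intermediate
12 | (2R,3R,4R)-2-[3,4-bis(benzyloxy)phenyl]-4-[(3,4-dimethoxyphenyl)methyl]-4-[(trimethylsilyl)oxy]oxolane-3-carbaldehyde | COc1ccc(C[C@]2(O[Si](C)(C)C)CO[C@@H](c3ccc(OCc4ccccc4)c(OCc4ccccc4)c3)[C@H]2C=O)cc1OC | intermediate (not isolated)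
13 | [(2R,3R,4R)-2-[3,4-bis(benzyloxy)phenyl]-4-[(3,4-dimethoxyphenyl)methyl]-4-[(trimethylsilyl)oxy]oxolan-3-yl]methanol | COc1ccc(C[C@]2(O[Si](C)(C)C)CO[C@@H](c3ccc(OCc4ccccc4)c(OCc4ccccc4)c3)[C@H]2CO)cc1OC | intermediate (not isolated)
14 | (3R,4R,5R)-5-[3,4-bis(benzyloxy)phenyl]-3-[(3,4-dimethoxyphenyl)methyl]-4-(hydroxymethyl)oxolan-3-ol | COc1ccc(C[C@]2(O)CO[C@@H](c3ccc(OCc4ccccc4)c(OCc4ccccc4)c3)[C@H]2CO)cc1OC | intermediate
15 | (3R,4R,5R)-5-(3,4-dihydroxyphenyl)-3-[(3,4-dimethoxyphenyl)methyl]-4-(hydroxymethyl)oxolan-3-ol | COc1ccc(C[C@]2(O)CO[C@@H](c3ccc(O)c(O)c3)[C@H]2CO)cc1OC | target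

**Step count and risks**

Total step count: 9. Longest linear sequence: 9 steps (1 to 15); 3 and 5 enter as purchased materials.

Steps most likely to fail:

Step 8. The kinetic cis selectivity at the aryl-bearing carbon may erode, by closure on the other face of the oxocarbenium ion or by reopening and equilibration of the aldehyde; Ferrier-type ionisation of the allylic silyl ether is a lesser concern.

Step 4. Facial control may be insufficient because the chiral ketone meets a substrate that is already racemic at the acetal carbon (matched and mismatched pairs), and the acetal C–H may be oxidised competitively. The fallback sets out from 4 and comes back at 7. The Shi epoxidation would be moved to the achiral free diol 4, where only the reagent decides the face, to give [(2S,3R)-2-[(3,4-dimethoxyphenyl)methyl]oxirane-2,3-diyl]dimethanol F1. Acetalisation of F1 with 5 (PPTS, 4 Å molecular sieves, CH2Cl2, rt) would then close the seven-membered acetal and give 7.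

Step 7. The syn-elimination has to run towards an oxygen-bearing carbon and may be slow, so that the selenoxide decomposes otherwise, benzeneselenenic acid adds back to the enol ether, or the vinyl acetal hydrolyses. The fallback sets out from 7 and comes back at 11. Epoxide 7 would be opened with Li2NiBr4 (THF, 0 °C to rt) at the less substituted carbon to the trans-bromohydrin (5S,6S)-2-[3,4-bis(benzyloxy)phenyl]-6-bromo-5-[(3,4-dimethoxyphenyl)methyl]-1,3-dioxepan-5-ol F2. Silylation with 1-(trimethylsilyl)imidazole would give {[(5S,6S)-2-[3,4-bis(benzyloxy)phenyl]-6-bromo-5-[(3,4-dimethoxyphenyl)methyl]-1,3-dioxepan-5-yl]oxy}trimethylsilane F3. Anti-E2 elimination of HBr with DBU (toluene, 90 °C), again possible only towards C7, should give 11.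

Further compounds
F1 | step 4 | [(2S,3R)-2-[(3,4-dimethoxyphenyl)methyl]oxirane-2,3-diyl]dimethanol | COc1ccc(C[C@@]2(CO)O[C@@H]2CO)cc1OC
F2 | step 7 | (5S,6S)-2-[3,4-bis(benzyloxy)phenyl]-6-bromo-5-[(3,4-dimethoxyphenyl)methyl]-1,3-dioxepan-5-ol | COc1ccc(C[C@]2(O)COC(c3ccc(OCc4ccccc4)c(OCc4ccccc4)c3)OC[C@@H]2Br)cc1OC
F3 | step 7 | {[(5S,6S)-2-[3,4-bis(benzyloxy)phenyl]-6-bromo-5-[(3,4-dimethoxyphenyl)methyl]-1,3-dioxepan-5-yl]oxy}trimethylsilane | COc1ccc(C[C@]2(O[Si](C)(C)C)COC(c3ccc(OCc4ccccc4)c(OCc4ccccc4)c3)OC[C@@H]2Br)cc1OC
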